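**Retrosynthetic overview**

- Feature: on ring A, the oxygenated carbon C19 (on C4) and the methyl C20 (on C10) are syn-diaxial on the β face. The second C4 carbon, C18, therefore shares the α face with the C10–C9 bond. C9–C10 and C7–C8 are the two ring B bonds that flank the C7=C8 olefin.
- Endgame: the acid is freed last. C12–C13 is cut as a B-alkyl Suzuki coupling of a C11=C12 vinyl group with a (Z)-3-iodobut-2-enoate. The tiglate goes on C19 just before, and the vinyl group is traced back to a C11 ester.
- Key disconnection: C9–C10 and C7–C8 are cut together as a type 2 intramolecular Diels–Alder reaction. A but-2-ynoate hung on the C18 oxygen adds to the diene C10=C5–C6=C7. The C18–O–C11 lactone is then opened and the spent arm is reduced to the C18 methyl.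
- Precursor: a prochiral 4,4-bis(hydroxymethyl) vinylcyclohexene made from 2-methylcyclohexanone. A lipase tells its two arms apart and sets C4, from which C10, C5 and C9 follow in turn.
- Ring order: ring A is bought. Ring B and the temporary seven-membered lactone close in the same step, and the lactone is then opened.

Key step: step 11

Numbering: labdane numbering is used for all compounds (C11 on C9, C17 on C8, C18 α and C19 β on C4, C20 on C10). TBS = tert-butyldimethylsilyl, TBDPS = tert-butyldiphenylsilyl.

Assumption: the lipase is taken to acetylate the pro-C18 arm; the sense must be found by screening, and since acylation of diol 10 and hydrolysis of its diacetate by one enzyme give opposite monoacetates, 11 is reachable in either case.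

**Step 1**
Reactants: 1 2-methylcyclohexanone
Product: 2 ethyl 3-methyl-2-oxocyclohexane-1-carboxylate (racemic, diastereomer and enol mixture)
Conditions: NaH, (EtO)2CO, THF, reflux; aq. HCl work-up
Reagents that add atoms: diethyl carbonate, CCOC(=O)OCC
Why: Claisen-type C-acylation of the ketone enolate ends on the CH2 side because only that β-keto ester is drained off as its stabilised sodium enolate.

**Step 2**
Reactants: 2 ethyl 3-methyl-2-oxocyclohexane-1-carboxylate
Product: 3 ethyl 1-(hydroxymethyl)-3-methyl-2-oxocyclohexane-1-carboxylate (racemic, diastereomer mixture)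
Conditions: 37% aq. HCHO, KHCO3 (0.2 equiv), THF, rt
Reagents that add atoms: formaldehyde, C=O
Why: Base-catalysed aldol hydroxymethylation occurs at the only doubly activated carbon and makes the quaternary carbon C4, still racemic, while the methyl-bearing stereocentre is erased in step 4.

**Step 3**
Reactants: 3 ethyl 1-(hydroxymethyl)-3-methyl-2-oxocyclohexane-1-carboxylate
Product: 4 ethyl 1-(TBS-oxymethyl)-3-methyl-2-oxocyclohexane-1-carboxylate (racemic, diastereomer mixture)
Conditions: TBSCl, imidazole, DMF, 0 °C to rt
Reagents that add atoms: tert-butyldimethylsilyl chloride, CC(C)(C)[Si](C)(C)Cl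
Why: Silyl ether formation blocks the retro-aldol loss of formaldehyde that a free β-hydroxy ketone would suffer under the strong base of step 4.

**Step 4**
Reactants: 4 ethyl 1-(TBS-oxymethyl)-3-methyl-2-oxocyclohexane-1-carboxylate
Product: 6 ethyl 1-(TBS-oxymethyl)-3-methyl-2-(trifluoromethylsulfonyloxy)cyclohex-2-ene-1-carboxylate (racemic), via potassium enolate 5 (not isolated)
Conditions: KN(SiMe3)2, THF, −78 °C; then PhNTf2, −78 °C to rt; aq. NH4Cl
Reagents that add atoms: N-phenylbis(trifluoromethanesulfonimide), O=S(=O)(N(c1ccccc1)S(=O)(=O)C(F)(F)F)C(F)(F)F; potassium bis(trimethylsilyl)amide, C[Si](C)(C)[N-][Si](C)(C)C.[K+] (potassium only in 5)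
Why: The ketone has a single α-hydrogen (on future C10), so deprotonation and O-sulfonylation can give only the tetrasubstituted C5=C10 enol triflate, as is established for 2,2,6-trisubstituted cyclohexanones.

**Step 5**
Reactants: 6 the enol triflate; 7 tributyl(vinyl)stannane
Product: 8 ethyl 1-(TBS-oxymethyl)-3-methyl-2-vinylcyclohex-2-ene-1-carboxylate (racemic)
Conditions: Pd(PPh3)4 (5 mol %), LiCl (3 equiv), THF, 65 °C
Reagents that add atoms: none
Why: Stille coupling of hindered cyclohexenyl triflates with vinylstannanes in the presence of LiCl is well established and installs C6=C7 of the diene.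

**Step 6**
Reactants: 8 ethyl 1-(TBS-oxymethyl)-3-methyl-2-vinylcyclohex-2-ene-1-carboxylate
Product: 10 (3-methyl-2-vinylcyclohex-2-ene-1,1-diyl)dimethanol (achiral, prochiral at C4), via racemic monosilyl alcohol 9 (not isolated)
Conditions: LiAlH4, THF, 0 °C; aqueous work-up; crude, Bu4NF, THF, rt; aq. NH4Cl
Reagents that add atoms: none
Why: Hydride reduction of the ester followed by fluoride desilylation makes both C4 arms CH2OH, which gives the prochiral diol that desymmetrisation needs.

**Step 7**
Reactants: 10 (3-methyl-2-vinylcyclohex-2-ene-1,1-diyl)dimethanol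
Product: 11 (R)-[1-(hydroxymethyl)-3-methyl-2-vinylcyclohex-2-en-1-yl]methyl acetate (acetate on the pro-C18 arm)
Conditions: immobilised Burkholderia cepacia lipase (Amano PS), vinyl acetate, i-Pr2O, 25 °C
Reagents that add atoms: vinyl acetate, C=COC(C)=O
Why: Lipase-catalysed irreversible transesterification is a known way to desymmetrise 2,2-disubstituted propane-1,3-diols, and the enzyme should tell the bulky sp2 side (C5) from the CH2 side (C3) of ring A and so fix the absolute configuration at C4.

**Step 8**
Reactants: 11 the (R)-monoacetate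
Product: 12 (S)-[1-(TBDPS-oxymethyl)-3-methyl-2-vinylcyclohex-2-en-1-yl]methyl acetate
Conditions: TBDPSCl, imidazole, DMF, 0 °C to rt
Reagents that add atoms: tert-butyldiphenylsilyl chloride, CC(C)(C)[Si](Cl)(c1ccccc1)c1ccccc1
Why: Prompt silylation caps the pro-C19 arm before acetyl migration between the arms can racemise C4, and it installs a group that outlasts the heat, methoxide, radical and hydride steps ahead, which an acetate would not.

**Step 9**
Reactants: 12 the (S)-silyl acetate
Product: 13 (S)-[1-(TBDPS-oxymethyl)-3-methyl-2-vinylcyclohex-2-en-1-yl]methanol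
Conditions: K2CO3 (0.2 equiv), MeOH, 0 °C
Reagents that add atoms: none
Why: Carbonate-catalysed transesterification frees the pro-C18 arm under cold protic conditions in which migration of the bulky silyl group between the arms is not expected.

**Step 10**
Reactants: 13 the (S)-monosilyl alcohol; 14 but-2-ynoic acid
Product: 15 (S)-[1-(TBDPS-oxymethyl)-3-methyl-2-vinylcyclohex-2-en-1-yl]methyl but-2-ynoate
Conditions: DCC, DMAP (0.1 equiv), CH2Cl2, 0 °C
Reagents that add atoms: none
Why: Steglich esterification acylates the neopentyl alcohol under near-neutral conditions, with DMAP kept catalytic and cold to avoid ynoate to allenoate isomerisation.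

**Step 11**
Reactants: 15 the (S)-but-2-ynoate
Product: 16 19-(TBDPS-oxy)-12,13,14,15,16-pentanorlabda-5,8-dien-11,18-olide (C11(=O)–O–C18 lactone on the α face, C19 and C20 both β)
Conditions: o-dichlorobenzene (0.005 M, degassed), BHT, 180 °C, sealed vessel
Reagents that add atoms: none
Why: Proposed new method: a concerted but asynchronous thermal [4+2] cycloaddition joins the ynoate α-carbon (future C9) to the fully substituted diene terminus C10 and the β-carbon (C8, bearing C17) to C7, leaving C5=C6 and C8=C9. The closest known reaction types are type 2 intramolecular Diels–Alder reactions of ester-tethered alkynes, which give bridgehead dienes, and intermolecular additions of acetylenic esters to 1-vinyl-2,6,6-trialkylcyclohexenes, which make the same quaternary C10; a tether anchored on a ring carbon next to the diene has not been tried. Ring B closes as the six-membered cycloaddition ring, and the seven-membered lactone (C4–C18–O–C11–C9–C10–C5) closes as the tether ring, which requires the E rotamer of the ester that the polar solvent helps to populate. C10 is the only new stereocentre and is controlled by C4: the four-atom tether (C4, C18, O, C11) can lay the alkyne only under the α face on which C18 stands, so C9 bonds to C10 from that face and C20 is turned to the β face, syn to C19. The step therefore needs facial selectivity at C10 and the C9-to-C10 regiochemistry, and both are secured by the short tether, since neither the reversed orientation nor the β face can be reached. What the substrate does not secure is the rate, because the s-cis diene is crowded by C20 and the product holds two bridgehead olefins; the high exothermicity of alkyne cycloaddition, the pre-organisation by the quaternary C4 and high dilution in the presence of BHT are relied on to let it outrun [1,5]-hydrogen shift and oligomerisation.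

**Step 12**
Reactants: 16 the lactone-bridged 5,8-diene
Product: 17 methyl 18-hydroxy-19-(TBDPS-oxy)-12,13,14,15,16-pentanorlabda-5,8-dien-11-oate
Conditions: NaOMe (0.2 equiv), MeOH–THF, 0 °C
Reagents that add atoms: methanol, CO
Why: Methoxide-catalysed transesterification should open the lactone readily because it releases the strain of the bridged diene, turning C11 into the methyl ester and freeing C18–OH while the silyl ether on C19 stays.

**Step 13**
Reactants: 17 the hydroxy ester 5,8-diene
Product: 18 methyl 18-hydroxy-19-(TBDPS-oxy)-12,13,14,15,16-pentanorlabd-8-en-11-oate (5α-H, trans-decalin)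
Conditions: [Ir(cod)(PCy3)(py)]PF6 (10 mol %), H2 (1–4 atm), CH2Cl2, rt
Reagents that add atoms: none
Why: Hydroxyl-directed homogeneous hydrogenation should reduce the hindered trisubstituted C5=C6 bond from the α face, where the homoallylic C18–OH binds iridium and which is also the face away from C19 and C20, setting 5α-H and sparing the tetrasubstituted, electron-poor C8=C9 bond.

**Step 14**
Reactants: 18 the 5α hydroxy ester
Product: 19 methyl 18-iodo-19-(TBDPS-oxy)-12,13,14,15,16-pentanorlabd-8-en-11-oate
Conditions: I2, PPh3, imidazole, toluene, 90 °C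
Reagents that add atoms: iodine, II
Why: Appel-type iodination (Garegg–Samuelsson conditions) converts the equatorial neopentyl alcohol into the iodide on heating by direct displacement without skeletal rearrangement.

**Step 15**
Reactants: 19 the C18 iodide
Product: 20 methyl 19-(TBDPS-oxy)-12,13,14,15,16-pentanorlabd-8-en-11-oate
Conditions: Bu3SnH, AIBN, toluene, 85 °C
Reagents that add atoms: none
Why: Tin hydride radical dehalogenation turns C18–I into the C18 methyl through a primary radical that has no olefin within cyclisation range.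

**Step 16**
Reactants: 20 the Δ8 ester
Product: 21 methyl 7-bromo-19-(TBDPS-oxy)-12,13,14,15,16-pentanorlabd-8-en-11-oate (C7 epimers, configuration irrelevant)
Conditions: NBS, AIBN, PhCF3, 80 °C; used crude
Reagents that add atoms: N-bromosuccinimide, O=C1CCC(=O)N1Br
Why: Wohl–Ziegler bromination should attack the ring allylic CH2 (C7) in preference to the C17 methyl, as it does in β-cyclogeranate and β-ionone rings, and so marks the γ-carbon from which the dienolate has to be made.

**Step 17**
Reactants: 21 the 7-bromide
Product: 23 methyl 19-(TBDPS-oxy)-12,13,14,15,16-pentanorlabd-7-en-11-oate (9α-H, C11 β-equatorial), via bromozinc dienolate 22 (not isolated)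
Conditions: Zn dust, AcOH–Et2O, 0 °C
Reagents that add atoms: zinc, [Zn] (only in 22)
Why: Zinc reduction of the γ-bromo enoate gives only the endocyclic C7=C8 dienolate (direct amide-base deprotonation would instead take the C17 proton syn to the ester and lead to the exocyclic olefin), and kinetic α-protonation from the α face opposite axial C20 sets 9α-H, which is also the more stable epimer.

**Step 18**
Reactants: 23 the Δ7 ester
Product: 24 19-(TBDPS-oxy)-12,13,14,15,16-pentanorlabd-7-en-11-ol
Conditions: LiAlH4, Et2O, 0 °C to rt; aqueous work-up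
Reagents that add atoms: none
Why: Hydride reduction of the hindered ester to the primary alcohol touches neither the isolated olefin nor the silyl ether nor C9.

**Step 19**
Reactants: 24 the C11 alcohol
Product: 25 19-(TBDPS-oxy)-12,13,14,15,16-pentanorlabd-7-en-11-al
Conditions: DMP, NaHCO3, CH2Cl2, 0 °C
Reagents that add atoms: none
Why: Dess–Martin oxidation under bicarbonate buffer gives the β,γ-unsaturated aldehyde without acid or base strong enough to epimerise C9 or draw the olefin into conjugation.

**Step 20**
Reactants: 25 the C11 aldehyde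
Product: 26 19-(TBDPS-oxy)-13,14,15,16-tetranorlabda-7,11-diene
Conditions: Ph3PCH3Br, KN(SiMe3)2, THF, 0 °C; then 25, −78 to 0 °C
Reagents that add atoms: methyltriphenylphosphonium bromide, C[P+](c1ccccc1)(c1ccccc1)c1ccccc1.[Br-]
Why: Wittig methylenation with the non-stabilised ylide at low temperature should be faster than enolisation, and C9 already carries its substituent in the stable equatorial position.

**Step 21**
Reactants: 26 the silyl ether diene
Product: 27 13,14,15,16-tetranorlabda-7,11-dien-19-ol
Conditions: Bu4NF, THF, 50 °C; aq. NH4Cl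
Reagents that add atoms: none
Why: Fluoride desilylation of the hindered axial neopentyl ether can be pushed by warming here because the molecule holds only olefins at this stage.

**Step 22**
Reactants: 27 the C19 alcohol; 28 tigloyl chloride, (E)-2-methylbut-2-enoyl chloride
Product: 29 13,14,15,16-tetranorlabda-7,11-dien-19-yl (E)-2-methylbut-2-enoate
Conditions: pyridine, DMAP (cat.), CH2Cl2, 0 to 40 °C
Reagents that add atoms: none
Why: DMAP-catalysed acylation with a weak base avoids the vinylketene pathway, and the tiglate is the stable geometric isomer, so the E olefin is kept.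

**Step 23**
Reactants: 30 (Z)-3-iodobut-2-enoic acid
Product: 31 2-(trimethylsilyl)ethyl (Z)-3-iodobut-2-enoate
Conditions: Me3SiCH2CH2OH, PPh3, DIAD, THF, 0 °C
Reagents that add atoms: 2-(trimethylsilyl)ethanol, C[Si](C)(C)CCO
Why: Mitsunobu esterification is neutral and free of nucleophilic amine, so addition–elimination at the β-iodo enoate and Z to E leakage are avoided, and the silylethyl ester, unlike an allyl ester, is inert to zerovalent palladium in step 24.

**Step 24**
Reactants: 29 the vinyl tiglate; 31 2-(trimethylsilyl)ethyl (Z)-3-iodobut-2-enoate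
Product: 33 2-(trimethylsilyl)ethyl 19-tigloyloxylabda-7,13(Z)-dien-15-oate, via B-alkyl-9-BBN adduct 32 (not isolated)
Conditions: 9-BBN, THF, rt; then 31, Pd(dppf)Cl2 (5 mol %), AsPh3, aq. Cs2CO3, DMF, rt
Reagents that add atoms: 9-borabicyclo[3.3.1]nonane, [H]B1C2CCCC1CCC2 (boron only in 32)
Why: 9-BBN should add only to the monosubstituted C11=C12 olefin with boron on C12, leaving the trisubstituted C7=C8 and tiglate olefins alone, and the B-alkyl Suzuki–Miyaura coupling forms C12–C13 with retention of the iodide geometry so that C12 ends cis to C15 (13Z).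

**Step 25**
Reactants: 33 the silylethyl ester
Product: 34 19-tigloyloxylabda-7,13(Z)-dien-15-oic acid, (4S,5R,9S,10R), the target
Conditions: Bu4NF, THF, 0 °C to rt; aq. NH4Cl and dilute HCl work-up
Reagents that add atoms: none
Why: Fluoride attacks silicon and the ester fragments by β-elimination to ethene and the carboxylate, conditions that leave the hindered tiglate, both olefin geometries and all four stereocentres untouched.

**Compound list**

1 | 2-methylcyclohexanone | CC1CCCCC1=O | starting material
2 | ethyl 3-methyl-2-oxocyclohexane-1-carboxylate | CCOC(=O)C1CCCC(C)C1=O | intermediate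
3 | ethyl 1-(hydroxymethyl)-3-methyl-2-oxocyclohexane-1-carboxylate | CCOC(=O)C1(CO)CCCC(C)C1=O | intermediate
4 | ethyl 1-(TBS-oxymethyl)-3-methyl-2-oxocyclohexane-1-carboxylate | CCOC(=O)C1(CO[Si](C)(C)C(C)(C)C)CCCC(C)C1=O | intermediate
5 | potassium enolate of 4 | CCOC(=O)C1(CO[Si](C)(C)C(C)(C)C)CCCC(C)=C1[O-].[K+] | intermediate
6 | ethyl 1-(TBS-oxymethyl)-3-methyl-2-(trifluoromethylsulfonyloxy)cyclohex-2-ene-1-carboxylate | CCOC(=O)C1(CO[Si](C)(C)C(C)(C)C)CCCC(C)=C1OS(=O)(=O)C(F)(F)F | intermediate
7 | tributyl(vinyl)stannane | C=C[Sn](CCCC)(CCCC)CCCC | starting material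
8 | ethyl 1-(TBS-oxymethyl)-3-methyl-2-vinylcyclohex-2-ene-1-carboxylate | CCOC(=O)C1(CO[Si](C)(C)C(C)(C)C)CCCC(C)=C1C=C | intermediate
9 | [1-(TBS-oxymethyl)-3-methyl-2-vinylcyclohex-2-en-1-yl]methanol (racemic) | OCC1(CO[Si](C)(C)C(C)(C)C)CCCC(C)=C1C=C | intermediate
10 | (3-methyl-2-vinylcyclohex-2-ene-1,1-diyl)dimethanol | OCC1(CO)CCCC(C)=C1C=C | intermediate
11 | (R)-[1-(hydroxymethyl)-3-methyl-2-vinylcyclohex-2-en-1-yl]methyl acetate | OC[C@@]1(COC(C)=O)CCCC(C)=C1C=C | intermediate
12 | (S)-[1-(TBDPS-oxymethyl)-3-methyl-2-vinylcyclohex-2-en-1-yl]methyl acetate | CC(C)(C)[Si](c1ccccc1)(c1ccccc1)OC[C@@]1(COC(C)=O)CCCC(C)=C1C=C | intermediate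
13 | (S)-[1-(TBDPS-oxymethyl)-3-methyl-2-vinylcyclohex-2-en-1-yl]methanol | CC(C)(C)[Si](c1ccccc1)(c1ccccc1)OC[C@@]1(CO)CCCC(C)=C1C=C | intermediate
14 | but-2-ynoic acid | CC#CC(=O)O | starting material
15 | (S)-[1-(TBDPS-oxymethyl)-3-methyl-2-vinylcyclohex-2-en-1-yl]methyl but-2-ynoate | CC(C)(C)[Si](c1ccccc1)(c1ccccc1)OC[C@@]1(COC(=O)C#CC)CCCC(C)=C1C=C | intermediate
16 | 19-(TBDPS-oxy)-12,13,14,15,16-pentanorlabda-5,8-dien-11,18-olide | CC(C)(C)[Si](c1ccccc1)(c1ccccc1)OC[C@@]12CCC[C@]3(C)C(=C(C)CC=C13)C(=O)OC2 | intermediate
17 | methyl 18-hydroxy-19-(TBDPS-oxy)-12,13,14,15,16-pentanorlabda-5,8-dien-11-oate | CC(C)(C)[Si](c1ccccc1)(c1ccccc1)OC[C@@]1(CO)CCC[C@]2(C)C(C(=O)OC)=C(C)CC=C12 | intermediate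
18 | methyl 18-hydroxy-19-(TBDPS-oxy)-12,13,14,15,16-pentanorlabd-8-en-11-oate (5α-H) | CC(C)(C)[Si](c1ccccc1)(c1ccccc1)OC[C@@]1(CO)CCC[C@]2(C)C(C(=O)OC)=C(C)CC[C@@H]12 | intermediate
19 | methyl 18-iodo-19-(TBDPS-oxy)-12,13,14,15,16-pentanorlabd-8-en-11-oate | CC(C)(C)[Si](c1ccccc1)(c1ccccc1)OC[C@@]1(CI)CCC[C@]2(C)C(C(=O)OC)=C(C)CC[C@@H]12 | intermediate
20 | methyl 19-(TBDPS-oxy)-12,13,14,15,16-pentanorlabd-8-en-11-oate | CC(C)(C)[Si](c1ccccc1)(c1ccccc1)OC[C@@]1(C)CCC[C@]2(C)C(C(=O)OC)=C(C)CC[C@@H]12 | intermediate
21 | methyl 7-bromo-19-(TBDPS-oxy)-12,13,14,15,16-pentanorlabd-8-en-11-oate (C7 epimers) | CC(C)(C)[Si](c1ccccc1)(c1ccccc1)OC[C@@]1(C)CCC[C@]2(C)C(C(=O)OC)=C(C)C(Br)C[C@@H]12 | intermediate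
22 | bromozinc 7,9(11)-dienolate of the C11 methyl ester | CC(C)(C)[Si](c1ccccc1)(c1ccccc1)OC[C@@]1(C)CCC[C@]2(C)C(=C(OC)O[Zn]Br)C(C)=CC[C@@H]12 | intermediate
23 | methyl 19-(TBDPS-oxy)-12,13,14,15,16-pentanorlabd-7-en-11-oate (9α-H) | CC(C)(C)[Si](c1ccccc1)(c1ccccc1)OC[C@@]1(C)CCC[C@]2(C)[C@@H](C(=O)OC)C(C)=CC[C@@H]12 | intermediate
24 | 19-(TBDPS-oxy)-12,13,14,15,16-pentanorlabd-7-en-11-ol | CC(C)(C)[Si](c1ccccc1)(c1ccccc1)OC[C@@]1(C)CCC[C@]2(C)[C@@H](CO)C(C)=CC[C@@H]12 | intermediate
25 | 19-(TBDPS-oxy)-12,13,14,15,16-pentanorlabd-7-en-11-al | CC(C)(C)[Si](c1ccccc1)(c1ccccc1)OC[C@@]1(C)CCC[C@]2(C)[C@@H](C=O)C(C)=CC[C@@H]12 | intermediate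
26 | 19-(TBDPS-oxy)-13,14,15,16-tetranorlabda-7,11-diene | CC(C)(C)[Si](c1ccccc1)(c1ccccc1)OC[C@@]1(C)CCC[C@]2(C)[C@@H](C=C)C(C)=CC[C@@H]12 | intermediate
27 | 13,14,15,16-tetranorlabda-7,11-dien-19-ol | OC[C@@]1(C)CCC[C@]2(C)[C@@H](C=C)C(C)=CC[C@@H]12 | intermediate
28 | tigloyl chloride | C/C=C(\C)C(=O)Cl | starting material
29 | 13,14,15,16-tetranorlabda-7,11-dien-19-yl (E)-2-methylbut-2-enoate | C/C=C(\C)C(=O)OC[C@@]1(C)CCC[C@]2(C)[C@@H](C=C)C(C)=CC[C@@H]12 | intermediate
30 | (Z)-3-iodobut-2-enoic acid | C/C(I)=C/C(=O)O | starting material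
31 | 2-(trimethylsilyl)ethyl (Z)-3-iodobut-2-enoate | C/C(I)=C/C(=O)OCC[Si](C)(C)C | intermediate
32 | 9-(19-tigloyloxy-13,14,15,16-tetranorlabd-7-en-12-yl)-9-borabicyclo[3.3.1]nonane | C/C=C(\C)C(=O)OC[C@@]1(C)CCC[C@]2(C)[C@@H](CCB3C4CCCC3CCC4)C(C)=CC[C@@H]12 | intermediate
33 | 2-(trimethylsilyl)ethyl 19-tigloyloxylabda-7,13(Z)-dien-15-oate | C/C=C(\C)C(=O)OC[C@@]1(C)CCC[C@]2(C)[C@@H](CC/C(C)=C\C(=O)OCC[Si](C)(C)C)C(C)=CC[C@@H]12 | intermediate
34 | 19-tigloyloxylabda-7,13(Z)-dien-15-oic acid (CNP0249147.2) | C/C=C(\C)C(=O)OC[C@@]1(C)CCC[C@]2(C)[C@@H](CC/C(C)=C\C(=O)O)C(C)=CC[C@@H]12 | target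

**Step count**

Total step count: 25. Longest linear sequence: 24 (steps 1–22, 24 and 25; step 23 is the side branch).

**Steps most likely to fail**

1. Step 11.
   - Risk: the cycloaddition may be too slow to compete with a [1,5]-hydrogen shift from C20 to C7 in the cisoid diene, or with oligomerisation. The transition state has to pay for the E rotamer of the ester, the crowded s-cis diene and the strain of two bridgehead olefins.
   - Fallback (known chemistry): the tether is given up. Setting out from 12, the diene is heated with excess methyl but-2-ynoate under high pressure (about 12 kbar, 60 °C). This is the established intermolecular addition of acetylenic esters to 1-vinyl-2,6,6-trisubstituted cyclohexenes.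
   - It should give methyl 18-acetoxy-19-(TBDPS-oxy)-12,13,14,15,16-pentanorlabda-5,8-dien-11-oate F1. Regiochemistry then rests on the polarisation of the diene by the two alkyl groups on C10 (ortho rule). C4 exerts no facial control, so the C10 epimers would have to be separated by chromatography.
   - Acetate removal with K2CO3 in MeOH brings the material back to the route at 17.

2. Step 16.
   - Risk: poor site selectivity between C7 and C17, over-bromination, or loss of HBr on heating.
   - Fallback: the olefin is moved in two ionic steps instead. Setting out from 20, deprotonation with LiN(i-Pr)2 in THF at −78 °C followed by an AcOH quench (deconjugative protonation, expected at the syn C17 methyl) should give methyl 19-(TBDPS-oxy)-12,13,14,15,16-pentanorlabd-8(17)-en-11-oate F2.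
   - Acid-catalysed exo-to-endo isomerisation (TsOH, benzene, 50 °C) then follows. The C8 cation should lose the C7 proton rather than the C9 proton next to the ester, as in the γ- to α-cyclogeranate change. The route is rejoined at 23.

3. Step 13.
   - Risk: slow or incomplete reduction of an olefin flanked by two quaternary carbons, olefin migration within the skipped diene, or catalyst deactivation.
   - Fallback: hydrogen-atom-transfer hydrogenation with Mn(dpm)3, PhSiH3 and t-BuOOH in i-PrOH. This stepwise radical reduction does not need metal access to the olefin face and favours the more stable trans-decalin.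
   - It sets out from 17 and returns at 18, and it makes no new compound (F0).

**Further compounds**

F1 | step 11 | methyl 18-acetoxy-19-(TBDPS-oxy)-12,13,14,15,16-pentanorlabda-5,8-dien-11-oate | CC(C)(C)[Si](c1ccccc1)(c1ccccc1)OC[C@@]1(COC(C)=O)CCC[C@]2(C)C(C(=O)OC)=C(C)CC=C12
F2 | step 16 | methyl 19-(TBDPS-oxy)-12,13,14,15,16-pentanorlabd-8(17)-en-11-oate (9α-H) | CC(C)(C)[Si](c1ccccc1)(c1ccccc1)OC[C@@]1(C)CCC[C@]2(C)[C@@H](C(=O)OC)C(=C)CC[C@@H]12
F0 | step 13 | none | none
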